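**Plan**
- Retrosynthetic cuts: the aryl–acyl bond C5–C(=O) of the chalcone (aryllithium plus unsaturated Weinreb amide), the aryl–vinyl bond of the cinnamoyl unit (Heck), and the C2–C3 bond of the dihydrobenzofuran.
- Enabling feature: benzofuran C3 is a benzylic CH2 and C2 is an ether CH whose only other carbon neighbour is the quaternary carbinol carbon. C2–C3 can therefore come from a carbene on the benzylic carbon inserting into a C–H bond of an ArO–CH2–C(CH3)2O group.
- Forward order: the ether chain is put on a salicylaldehyde, the aldehyde becomes a sulfonylhydrazone, and carbene insertion closes the dihydrofuran ring (steps 1–5). The chroman ring is closed separately and extended by Heck coupling (steps 6–7). The halves are joined at C5 through a bromine carried from the start (step 8), and one acid step frees both hydroxyls (step 9).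
- Stereochemistry: C2 (R) is the only stereocentre and is set in step 5 by the chiral dirhodium carboxylate, which selects one of the two enantiotopic OCH2 hydrogens. The E alkene comes from the Heck reaction.
- Spectator groups: 6-OH as MOM ether, tertiary OH as triethylsilyl ether, and C5–Br as the acylation handle, which also makes the diazo carbon less nucleophilic.

Key step: step 5

Assumption: the sense of induction of the PTAD dirhodium catalyst with a carbene that carries one aryl group and hydrogen cannot be read from precedent; the route is written with the Rh2(PTAD)4 enantiomer that delivers the R ether, to be chosen by a pilot run.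

**Step 1**
Reactants: 1 5-bromo-2,4-dihydroxybenzaldehyde
Product: 2 5-bromo-2-hydroxy-4-(methoxymethoxy)benzaldehyde
Conditions: MOMCl (1.1 equiv), K2CO3 (1.2 equiv), acetone, 0 °C to rt
Reagents that add atoms: chloromethyl methyl ether, COCCl
Why: Williamson-type O-alkylation should go to the 4-OH, the more acidic and unencumbered phenol, because the 2-OH is held in a hydrogen bond to the ortho aldehyde.

**Step 2**
Reactants: 2 5-bromo-2-hydroxy-4-(methoxymethoxy)benzaldehyde; 3 isobutylene oxide (2,2-dimethyloxirane)
Product: 4 5-bromo-2-(2-hydroxy-2-methylpropoxy)-4-(methoxymethoxy)benzaldehyde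
Conditions: K2CO3 (0.5 equiv), DMF, 100 °C, sealed tube
Reagents that add atoms: none
Why: Base-mediated SN2 opening of the epoxide by the phenoxide at its unsubstituted CH2 (a Williamson-type etherification) should install the ArO–CH2–C(CH3)2OH chain, the alkoxide formed regenerating phenoxide by proton transfer.

**Step 3**
Reactants: 4 5-bromo-2-(2-hydroxy-2-methylpropoxy)-4-(methoxymethoxy)benzaldehyde
Product: 5 5-bromo-4-(methoxymethoxy)-2-[2-methyl-2-(triethylsilyloxy)propoxy]benzaldehyde
Conditions: TESCl (1.5 equiv), imidazole (3 equiv), DMAP (0.1 equiv), DMF, rt to 40 °C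
Reagents that add atoms: chlorotriethylsilane, CC[Si](Cl)(CC)CC
Why: Imidazole/DMAP-promoted silylation of the tertiary alcohol with the small triethylsilyl chloride should leave the MOM acetal intact (a silyl triflate is avoided for that reason) and removes the O–H bond that a carbene would otherwise attack.

**Step 4**
Reactants: 5 5-bromo-4-(methoxymethoxy)-2-[2-methyl-2-(triethylsilyloxy)propoxy]benzaldehyde
Product: 6 (E)-N'-{5-bromo-4-(methoxymethoxy)-2-[2-methyl-2-(triethylsilyloxy)propoxy]benzylidene}-2-(trifluoromethyl)benzenesulfonohydrazide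
Conditions: 2-(CF3)C6H4SO2NHNH2 (1.05 equiv), MeOH, rt
Reagents that add atoms: 2-(trifluoromethyl)benzenesulfonohydrazide, NNS(=O)(=O)c1ccccc1C(F)(F)F
Why: Hydrazone formation by condensation needs no added acid, so the MOM acetal and the silyl ether should survive, and the ortho-CF3 sulfonyl group is chosen because its hydrazone salts fragment to the diazo compound below room temperature.

**Step 5**
Reactants: 6 (E)-N'-{5-bromo-4-(methoxymethoxy)-2-[2-methyl-2-(triethylsilyloxy)propoxy]benzylidene}-2-(trifluoromethyl)benzenesulfonohydrazide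
Product: 9 (2R)-5-bromo-6-(methoxymethoxy)-2-[2-(triethylsilyloxy)propan-2-yl]-2,3-dihydro-1-benzofuran, via sodium sulfonylhydrazonide 7 (not isolated), via aryldiazomethane 8 (not isolated)
Conditions: NaH (2 equiv), Rh2(PTAD)4 (dirhodium tetrakis[(1-adamantyl)(N-phthalimido)acetate], 2 mol%) of the enantiomeric series that gives the R ether, CH2Cl2, −20 °C to rt
Reagents that add atoms: none
Why: Proposed new method: deprotonation of 6 gives salt 7, which loses sulfinate slowly (Bamford–Stevens fragmentation) and so releases diazo compound 8 at a low stationary concentration; the dirhodium tetracarboxylate converts 8, with loss of N2, into an electrophilic rhodium benzylidene whose carbene carbon inserts into one C–H bond of the ArO–CH2 group through a three-centre, hydride-transfer-like transition state. The closest known reaction type is the enantioselective dirhodium-catalysed intramolecular insertion of diaryl or aryl/alkyl (donor/donor) carbenes into ether α-C–H bonds to give 2,3-disubstituted dihydrobenzofurans, together with the established release of donor carbenes from sulfonylhydrazone salts; new here are a carbene with a single aryl donor and hydrogen, and a neopentyl-type OCH2 next to a silyloxy-bearing quaternary carbon. The dihydrofuran ring closes by 1,5-insertion, the C2–C3 bond forming within a five-membered array of the carbene carbon, two arene carbons, the ether oxygen and the OCH2 carbon. The C2 stereocentre is controlled only by the catalyst, whose chiral carboxylate pocket should let just one of the two enantiotopic OCH2 hydrogens reach the carbene. The step needs chemoselectivity for intramolecular insertion over azine or stilbene formation and over attack at other sites; this should be secured by the slow release of 8, the bromine meta to the carbene carbon (less nucleophilic diazo compound, more electrophilic carbene), the lack of any hydrogen for a 1,2-shift, the silyl cap on the tertiary oxygen (no O–H insertion), the absence of any alkene, and the fact that only the OCH2 hydrogens lie five atoms from the carbene carbon.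

**Step 6**
Reactants: 10 4-bromophenol; 11 isoprene
Product: 12 6-bromo-2,2-dimethylchroman
Conditions: isoprene (1.5 equiv, added slowly), 85% H3PO4, toluene, 35–50 °C
Reagents that add atoms: none
Why: Brønsted-acid Friedel–Crafts prenylation ortho to the hydroxyl (para is blocked by bromine) followed by Markovnikov hydroalkoxylation of the prenyl alkene should close the 2,2-dimethylchroman ring in one operation.

**Step 7**
Reactants: 12 6-bromo-2,2-dimethylchroman; 13 N-methoxy-N-methylacrylamide
Product: 14 (E)-3-(2,2-dimethylchroman-6-yl)-N-methoxy-N-methylacrylamide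
Conditions: Pd(OAc)2 (3 mol%), P(o-tol)3 (6 mol%), Et3N (2 equiv), DMF, 100 °C
Reagents that add atoms: none
Why: Mizoroki–Heck coupling of the aryl bromide with the acrylamide should give the E alkene through syn carbopalladation and syn β-hydride elimination, the Weinreb amide being inert under these conditions.

**Step 8**
Reactants: 9 (2R)-5-bromo-6-(methoxymethoxy)-2-[2-(triethylsilyloxy)propan-2-yl]-2,3-dihydro-1-benzofuran; 14 (E)-3-(2,2-dimethylchroman-6-yl)-N-methoxy-N-methylacrylamide
Product: 17 (E)-3-(2,2-dimethylchroman-6-yl)-1-{(2R)-6-(methoxymethoxy)-2-[2-(triethylsilyloxy)propan-2-yl]-2,3-dihydro-1-benzofuran-5-yl}prop-2-en-1-one, via aryllithium 15 (not isolated), via tetrahedral lithium adduct 16 (not isolated)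
Conditions: n-BuLi (1.05 equiv), THF, −78 °C, 15 min; then 14 (1.1 equiv), −78 to −20 °C; sat. aq. NH4Cl
Reagents that add atoms: none
Why: Bromine–lithium exchange at C5 outruns any deprotonation at −78 °C, and 1,2-addition of the aryllithium to the unsaturated Weinreb amide (Weinreb ketone synthesis) should stop at the chelated adduct, which releases the enone only on quench, while the C2 stereocentre carries no acidic hydrogen.

**Step 9**
Reactants: 17 (E)-3-(2,2-dimethylchroman-6-yl)-1-{(2R)-6-(methoxymethoxy)-2-[2-(triethylsilyloxy)propan-2-yl]-2,3-dihydro-1-benzofuran-5-yl}prop-2-en-1-one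
Product: 18 (E)-3-(2,2-dimethylchroman-6-yl)-1-[(2R)-6-hydroxy-2-(2-hydroxypropan-2-yl)-2,3-dihydro-1-benzofuran-5-yl]prop-2-en-1-one (CNP0327385.2)
Conditions: 3 M aq. HCl, MeOH/THF, rt
Reagents that add atoms: none
Why: Acid-catalysed solvolysis should cleave the MOM acetal (assisted by the neighbouring carbonyl) and the triethylsilyl ether together, under conditions too mild to ionise the tertiary alcohol, close the hydroxychalcone to a flavanone, or disturb the C2 ether stereocentre.

**Compound list**
1 | 5-bromo-2,4-dihydroxybenzaldehyde | O=Cc1cc(Br)c(O)cc1O | starting material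
2 | 5-bromo-2-hydroxy-4-(methoxymethoxy)benzaldehyde | O=Cc1cc(Br)c(OCOC)cc1O | intermediate
3 | isobutylene oxide (2,2-dimethyloxirane) | CC1(C)CO1 | starting material
4 | 5-bromo-2-(2-hydroxy-2-methylpropoxy)-4-(methoxymethoxy)benzaldehyde | O=Cc1cc(Br)c(OCOC)cc1OCC(C)(C)O | intermediate
5 | 5-bromo-4-(methoxymethoxy)-2-[2-methyl-2-(triethylsilyloxy)propoxy]benzaldehyde | O=Cc1cc(Br)c(OCOC)cc1OCC(C)(C)O[Si](CC)(CC)CC | intermediate
6 | (E)-N'-{5-bromo-4-(methoxymethoxy)-2-[2-methyl-2-(triethylsilyloxy)propoxy]benzylidene}-2-(trifluoromethyl)benzenesulfonohydrazide | COCOc1cc(OCC(C)(C)O[Si](CC)(CC)CC)c(/C=N/NS(=O)(=O)c2ccccc2C(F)(F)F)cc1Br | intermediate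
7 | sodium salt of hydrazone 6 (deprotonated at the sulfonamide nitrogen) | COCOc1cc(OCC(C)(C)O[Si](CC)(CC)CC)c(/C=N/[N-]S(=O)(=O)c2ccccc2C(F)(F)F)cc1Br.[Na+] | intermediate
8 | [5-bromo-4-(methoxymethoxy)-2-(2-methyl-2-triethylsilyloxypropoxy)phenyl]diazomethane | COCOc1cc(OCC(C)(C)O[Si](CC)(CC)CC)c(C=[N+]=[N-])cc1Br | intermediate
9 | (2R)-5-bromo-6-(methoxymethoxy)-2-[2-(triethylsilyloxy)propan-2-yl]-2,3-dihydro-1-benzofuran | COCOc1cc2O[C@@H](C(C)(C)O[Si](CC)(CC)CC)Cc2cc1Br | intermediate
10 | 4-bromophenol | Oc1ccc(Br)cc1 | starting material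
11 | isoprene | C=CC(C)=C | starting material
12 | 6-bromo-2,2-dimethylchroman | CC1(C)CCc2cc(Br)ccc2O1 | intermediate
13 | N-methoxy-N-methylacrylamide | C=CC(=O)N(C)OC | starting material
14 | (E)-3-(2,2-dimethylchroman-6-yl)-N-methoxy-N-methylacrylamide | CC1(C)CCc2cc(/C=C/C(=O)N(C)OC)ccc2O1 | intermediate
15 | {(2R)-6-(methoxymethoxy)-2-[2-(triethylsilyloxy)propan-2-yl]-2,3-dihydro-1-benzofuran-5-yl}lithium | COCOc1cc2O[C@@H](C(C)(C)O[Si](CC)(CC)CC)Cc2cc1[Li] | intermediate
16 | lithium alkoxide adduct of 15 and 14 (1-aryl-1-[methoxy(methyl)amino]-3-(2,2-dimethylchroman-6-yl)prop-2-en-1-olate, carbinol carbon unassigned) | CC1(C)CCc2cc(/C=C/C([O-])(N(C)OC)c3cc4c(cc3OCOC)O[C@@H](C(C)(C)O[Si](CC)(CC)CC)C4)ccc2O1.[Li+] | intermediate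
17 | (E)-3-(2,2-dimethylchroman-6-yl)-1-{(2R)-6-(methoxymethoxy)-2-[2-(triethylsilyloxy)propan-2-yl]-2,3-dihydro-1-benzofuran-5-yl}prop-2-en-1-one | CC1(C)CCc2cc(/C=C/C(=O)c3cc4c(cc3OCOC)O[C@@H](C(C)(C)O[Si](CC)(CC)CC)C4)ccc2O1 | intermediate
18 | (E)-3-(2,2-dimethylchroman-6-yl)-1-[(2R)-6-hydroxy-2-(2-hydroxypropan-2-yl)-2,3-dihydro-1-benzofuran-5-yl]prop-2-en-1-one | CC1(C)CCc2cc(/C=C/C(=O)c3cc4c(cc3O)O[C@@H](C(C)(C)O)C4)ccc2O1 | target

**Step count and risks**
Total steps: 9. Longest linear sequence: 7 (steps 1, 2, 3, 4, 5, 8, 9).

Steps most likely to fail: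

1. Step 5. The diazo compound may attack the rhodium carbene faster than the carbene inserts into the hindered, inductively deactivated OCH2 bond, giving azine or stilbene; the catalyst may also discriminate poorly between the two enantiotopic hydrogens. The fallback uses known chemistry, sets out from 2 and returns at 9, and makes the same C2–C3 bond by condensation. Rap–Stoermer reaction of 2 with chloroacetone (K2CO3, DMF, 80 °C) would give 1-[5-bromo-6-(methoxymethoxy)-1-benzofuran-2-yl]ethanone F1. MeMgBr (THF, 0 °C) would convert it into 2-[5-bromo-6-(methoxymethoxy)-1-benzofuran-2-yl]propan-2-ol F2, and TESCl/imidazole into 5-bromo-6-(methoxymethoxy)-2-[2-(triethylsilyloxy)propan-2-yl]-1-benzofuran F3. Asymmetric hydrogenation of the furan C2=C3 bond of this 2-alkylbenzofuran would then set C2 and give 9. The catalyst would be Ru(cod)(2-methylallyl)2 with the chiral N-heterocyclic carbene from SINpEt·HBF4 and KOtBu, under H2 in hexane at rt, with the ligand antipode chosen for the R product; the aryl bromide is expected to survive these mild homogeneous conditions.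

2. Step 8. The aryllithium may add in conjugate fashion to the unsaturated amide or be protonated before acylation. The fallback sets out from 9 and 12 and returns at 17, building the enone by condensation. The aryllithium from 9 (n-BuLi, THF, −78 °C) would be quenched with N-methoxy-N-methylacetamide to give 1-{(2R)-6-(methoxymethoxy)-2-[2-(triethylsilyloxy)propan-2-yl]-2,3-dihydro-1-benzofuran-5-yl}ethanone F4. Bromine–lithium exchange on 12 followed by DMF would give 2,2-dimethylchroman-6-carbaldehyde F5. Claisen–Schmidt condensation of F4 with F5 (KOH, EtOH/THF, 0 °C to rt) would give 17.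

3. Step 9. Once the phenol is free, acid may close it onto the enone (flavanone formation) or dehydrate the tertiary alcohol. The fallback sets out from 9 and returns at 18, with deprotection placed before the enone exists. The methyl ketone 1-{(2R)-6-(methoxymethoxy)-2-[2-(triethylsilyloxy)propan-2-yl]-2,3-dihydro-1-benzofuran-5-yl}ethanone F4, made from 9 as above, would be treated with HCl in MeOH to give 1-[(2R)-6-hydroxy-2-(2-hydroxypropan-2-yl)-2,3-dihydro-1-benzofuran-5-yl]ethanone F6. Claisen–Schmidt condensation of F6 with 2,2-dimethylchroman-6-carbaldehyde F5 (aq. KOH, EtOH, rt, then cold dilute acid to neutral pH) would give 18 directly, the phenol being held as its phenoxide during the condensation.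

**Further compounds**
F1 | step 5 | 1-[5-bromo-6-(methoxymethoxy)-1-benzofuran-2-yl]ethanone | CC(=O)c1cc2cc(Br)c(OCOC)cc2o1
F2 | step 5 | 2-[5-bromo-6-(methoxymethoxy)-1-benzofuran-2-yl]propan-2-ol | CC(C)(O)c1cc2cc(Br)c(OCOC)cc2o1
F3 | step 5 | 5-bromo-6-(methoxymethoxy)-2-[2-(triethylsilyloxy)propan-2-yl]-1-benzofuran | CC[Si](CC)(CC)OC(C)(C)c1cc2cc(Br)c(OCOC)cc2o1
F4 | step 8 | 1-{(2R)-6-(methoxymethoxy)-2-[2-(triethylsilyloxy)propan-2-yl]-2,3-dihydro-1-benzofuran-5-yl}ethanone | CC(=O)c1cc2c(cc1OCOC)O[C@@H](C(C)(C)O[Si](CC)(CC)CC)C2
F5 | step 8 | 2,2-dimethylchroman-6-carbaldehyde | CC1(C)CCc2cc(C=O)ccc2O1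
F6 | step 9 | 1-[(2R)-6-hydroxy-2-(2-hydroxypropan-2-yl)-2,3-dihydro-1-benzofuran-5-yl]ethanone | CC(=O)c1cc2c(cc1O)O[C@@H](C(C)(C)O)C2
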